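**Strategy**

Everything rests on reading the ring segment C9(=O)–C10(Cl)=C11, which abuts the quaternary acetoxy carbon C12 in the cyclopentenone ring, as one carbon (C10 with its chlorine) inserted into the C9–C11 bond of a cyclobutanone. In one operation dichlorocarbene adds to a cyclobutanone silyl enol ether and the strained adduct opens, so the four-membered ring grows to the cyclopentenone while the enone and the vinyl chloride appear together. The precursor is an enantioenriched 1-silyloxycyclobutene whose C3 (future C12) carries a silyl ether and the C13–C20 chain as an alkyne; its configuration is decided solely by which enantiotopic methylene, C11 and not C8, is enolised.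

Key step: step 7

Assumption: prostanoid numbering (C1 ester carbon to C20 methyl) is used for atom labels, and the (R,R)-amide of step 6 is assumed to remove a C11 proton; if it proves to take the C8 methylene, the (S,S)-amide is used with no other change.

**Route**

Step 1
Reactants: 1 3-(benzyloxy)cyclobutan-1-one
Product: 2 5-(benzyloxy)-1-oxaspiro[2.3]hexane (cis/trans mixture)
Conditions: Me3S(O)I, NaH, DMSO, rt
Reagents that add atoms: trimethylsulfoxonium iodide, C[S+](C)(C)=O.[I-]
Why: Corey–Chaykovsky epoxidation, in which the sulfoxonium ylide adds to the unhindered cyclobutanone carbonyl and the betaine closes to the spiro-epoxide; the cis/trans ratio is irrelevant because the benzyloxy carbon later becomes the C9 carbonyl.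

Step 2
Reactants: 2 5-(benzyloxy)-1-oxaspiro[2.3]hexane; 3 hept-1-yne
Product: 5 3-(benzyloxy)-1-(oct-2-yn-1-yl)cyclobutan-1-ol (cis/trans mixture), via lithium hept-1-ynide 4 (not isolated)
Conditions: n-BuLi, THF, −78 → 0 °C; then 2, DMPU, 0 → 45 °C; H2O
Reagents that add atoms: none
Why: SN2 opening of the 2,2-disubstituted epoxide at its methylene carbon by the lithium acetylide, run in a dipolar aprotic medium without a Lewis acid so that the oxaspirohexane cannot rearrange to a cyclopentanone, assembles C13–C20 and the tertiary C12 carbinol.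

Step 3
Reactants: 5 3-(benzyloxy)-1-(oct-2-yn-1-yl)cyclobutan-1-ol
Product: 6 [3-(benzyloxy)-1-(oct-2-yn-1-yl)cyclobutoxy](tert-butyl)dimethylsilane (cis/trans mixture)
Conditions: TBSOTf, 2,6-lutidine, CH2Cl2, 0 °C → rt
Reagents that add atoms: tert-butyldimethylsilyl trifluoromethanesulfonate, CC(C)(C)[Si](C)(C)OS(=O)(=O)C(F)(F)F
Why: Silylation of a tertiary alcohol with a silyl triflate and a hindered pyridine base is standard, and the resulting ether should survive amide bases, carbene generation and hydrogenation.

Step 4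
Reactants: 6 [3-(benzyloxy)-1-(oct-2-yn-1-yl)cyclobutoxy](tert-butyl)dimethylsilane
Product: 7 3-(tert-butyldimethylsilyloxy)-3-(oct-2-yn-1-yl)cyclobutan-1-ol (cis/trans mixture)
Conditions: DDQ, CH2Cl2/H2O, 525 nm LED, rt
Reagents that add atoms: none
Why: Visible-light-assisted oxidative debenzylation with DDQ (benzylic oxidation, then hydrolysis of the oxocarbenium ion) is chosen because, unlike hydrogenolysis, it leaves the alkyne untouched and spares the tertiary silyl ether.

Step 5
Reactants: 7 3-(tert-butyldimethylsilyloxy)-3-(oct-2-yn-1-yl)cyclobutan-1-ol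
Product: 8 3-(tert-butyldimethylsilyloxy)-3-(oct-2-yn-1-yl)cyclobutan-1-one
Conditions: Dess–Martin periodinane, CH2Cl2, rt
Reagents that add atoms: none
Why: Dess–Martin oxidation is a two-electron process that avoids the ring cleavage seen with one-electron oxidants on cyclobutanols and gives the prochiral ketone whose α-methylenes C8 and C11 are enantiotopic.

Step 6
Reactants: 8 3-(tert-butyldimethylsilyloxy)-3-(oct-2-yn-1-yl)cyclobutan-1-one
Product: 10 (S)-3-(tert-butyldimethylsilyloxy)-3-(oct-2-yn-1-yl)-1-(trimethylsilyloxy)cyclobut-1-ene, via lithium cyclobutenolate 9 (not isolated)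
Conditions: (R,R)-[PhCH(Me)]2NH, n-BuLi, LiCl, THF; Me3SiCl (in situ), then 8, −100 °C; filtration through Et3N-deactivated silica (pentane)
Reagents that add atoms: chlorotrimethylsilane, C[Si](C)(C)Cl
Why: Enantiotopic-group-selective deprotonation of a prochiral cyclobutanone by a C2-symmetric chiral lithium amide with internal silyl chloride quench (a desymmetrisation known for 3-substituted cyclobutanones) removes a C11 proton and not a C8 proton, which defines C12 as S, and the in situ silylation traps the enolate before it can expel the β-silyloxide.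

Step 7
Reactants: 10 (S)-3-(tert-butyldimethylsilyloxy)-3-(oct-2-yn-1-yl)-1-(trimethylsilyloxy)cyclobut-1-ene; 11 sodium trichloroacetate
Product: 13 (S)-4-(tert-butyldimethylsilyloxy)-2-chloro-4-(oct-2-yn-1-yl)cyclopent-2-en-1-one, via dichlorobicyclopentane 12 (not isolated)
Conditions: Cl3CCO2Na, BnEt3NCl (cat.), CHCl3 (ethanol-free), 55–60 °C; aq. NaHCO3
Reagents that add atoms: none
Why: Dichlorocarbene, freed by decarboxylation of the trichloroacetate under anhydrous, neutral conditions, adds as an electrophile in a [2+1] cycloaddition to the electron-rich C9=C11 enol ether bond of 10 and gives the dichlorobicyclo[2.1.0]pentane 12. The cyclopropane of 12 then ionises with loss of the chloride lying over the four-membered ring, the only one whose departure fits the disrotatory cyclopropyl-to-allyl motion that keeps the allyl unit cis inside a ring; the C9 oxygen lone pair assists, the old C9–C11 bond breaks, and chloride strips the trimethylsilyl group from the 2-chloro-1-silyloxyallyl cation to leave enone 13. The closest known reaction type is the dihalocarbene one-carbon homologation of cyclic silyl enol ethers to 2-halocycloalk-2-enones, applied here to a cyclobutene. The cyclopentenone ring is thus closed by ring enlargement and not by cyclisation: C10 is stitched in through the new C9–C10 and C10–C11 bonds, and release of bicyclopentane strain drives the opening. No stereocentre is formed, because the bridgehead centres of 12 vanish again and both faces of carbene attack converge, while C12, fixed in step 6, is not touched. The selectivity needed is attack at the enol ether and not at the side chain or at silicon, secured by carrying C14–C15 as a poorly nucleophilic alkyne and by the neutral carbene source, and the moderate temperature keeps carbene capture ahead of conrotatory opening of the 3-silyloxycyclobutene.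

Step 8
Reactants: 13 (S)-4-(tert-butyldimethylsilyloxy)-2-chloro-4-(oct-2-yn-1-yl)cyclopent-2-en-1-one
Product: 14 (S)-4-(tert-butyldimethylsilyloxy)-2-chloro-4-[(Z)-oct-2-en-1-yl]cyclopent-2-en-1-one
Conditions: H2 (1 atm, one equivalent taken up), Pd/CaCO3/Pb(OAc)2, quinoline, EtOAc, rt
Reagents that add atoms: none
Why: Lindlar semihydrogenation delivers H2 syn on lead-poisoned palladium to give the 14Z alkene, the alkyne binding far more strongly than the hindered, electron-poor chloroenone, whose C=C and C–Cl bonds are expected to stay intact.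

Step 9
Reactants: 15 methyl hex-5-ynoate
Product: 17 methyl 7-hydroxyhept-5-ynoate, via lithium acetylide 16 (not isolated)
Conditions: n-BuLi, THF, −78 °C; (CH2O)n, −78 °C → rt; AcOH
Reagents that add atoms: paraformaldehyde (as formaldehyde), C=O
Why: Hydroxymethylation of a terminal alkyne, in which deprotonation of the sp C–H by n-BuLi at −78 °C outruns addition to the methyl ester and the acetylide then adds to formaldehyde released from the polymer.

Step 10
Reactants: 17 methyl 7-hydroxyhept-5-ynoate
Product: 18 methyl (Z)-7-hydroxyhept-5-enoate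
Conditions: H2 (1 atm), Pd/CaCO3/Pb(OAc)2, quinoline, EtOAc, rt
Reagents that add atoms: none
Why: Lindlar semihydrogenation of the propargylic alcohol gives the Z allylic alcohol by syn addition of H2.

Step 11
Reactants: 18 methyl (Z)-7-hydroxyhept-5-enoate
Product: 19 methyl (Z)-7-oxohept-5-enoate
Conditions: PhI(OAc)2, TEMPO (cat.), CH2Cl2, 0 °C → rt; used at once
Reagents that add atoms: none
Why: TEMPO-catalysed oxoammonium oxidation with PhI(OAc)2 converts the allylic alcohol to the enal under near-neutral conditions of the kind that preserve Z enals.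

Step 12
Reactants: 14 (S)-4-(tert-butyldimethylsilyloxy)-2-chloro-4-[(Z)-oct-2-en-1-yl]cyclopent-2-en-1-one; 19 methyl (Z)-7-oxohept-5-enoate
Product: 21 methyl (5Z,12S,14Z)-12-(tert-butyldimethylsilyloxy)-10-chloro-7-hydroxy-9-oxoprosta-5,10,14-trienoate (C7/C8 diastereomer mixture), via lithium dienolate 20 (not isolated)
Conditions: LiN(i-Pr)2, THF, −78 °C; then 19, −78 °C; AcOH
Reagents that add atoms: none
Why: Kinetic deprotonation at C8, the only enolisable position because C12 is quaternary, gives the cross-conjugated lithium dienolate, which undergoes 1,2-aldol addition to the Z-enal at −78 °C without expelling the β-silyloxy group; the new C7 and C8 centres form as a mixture that the next step erases.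

Step 13
Reactants: 21 methyl (5Z,12S,14Z)-12-(tert-butyldimethylsilyloxy)-10-chloro-7-hydroxy-9-oxoprosta-5,10,14-trienoate
Product: 23 methyl (5Z,7E,12R,14Z)-12-(tert-butyldimethylsilyloxy)-10-chloro-9-oxoprosta-5,7,10,14-tetraenoate, via allylic mesylate 22 (not isolated)
Conditions: MsCl, Et3N (excess), CH2Cl2, −20 °C → rt
Reagents that add atoms: none
Why: Mesylation of the C7 hydroxyl followed by E1cB elimination through the C8 enolate (completion of the aldol condensation) creates C7=C8, the 7E isomer with C6 turned away from the C9 carbonyl being expected to predominate and the 7Z isomer being removed by chromatography.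

Step 14
Reactants: 23 methyl (5Z,7E,12R,14Z)-12-(tert-butyldimethylsilyloxy)-10-chloro-9-oxoprosta-5,7,10,14-tetraenoate
Product: 24 methyl (5Z,7E,12R,14Z)-10-chloro-12-hydroxy-9-oxoprosta-5,7,10,14-tetraenoate
Conditions: 48% aq. HF, MeCN, 0 °C → rt
Reagents that add atoms: none
Why: Fluoride-driven cleavage of the tertiary silyl ether (Si–F bond formation) in an acidic, non-nucleophilic medium should tolerate the cross-conjugated chlorodienone, the ester and both Z alkenes, which basic fluoride sources would endanger.

Step 15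
Reactants: 24 methyl (5Z,7E,12R,14Z)-10-chloro-12-hydroxy-9-oxoprosta-5,7,10,14-tetraenoate
Product: 25 methyl (5Z,7E,12R,14Z)-12-acetoxy-10-chloro-9-oxoprosta-5,7,10,14-tetraenoate
Conditions: Ac2O, DMAP (cat.), pyridine, CH2Cl2, rt
Reagents that add atoms: acetic anhydride, CC(=O)OC(C)=O
Why: DMAP-catalysed acyl transfer to the hindered tertiary C12 alcohol gives the acetate with retention, since the C12–O bond is never broken.

**Compound list**

Compounds 2, 5, 6 and 7 are achiral cis/trans mixtures that converge at 8, so their SMILES carry no ring descriptors.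

1 | 3-(benzyloxy)cyclobutan-1-one | O=C1CC(OCc2ccccc2)C1 | starting material
2 | 5-(benzyloxy)-1-oxaspiro[2.3]hexane (cis/trans mixture) | C1OC12CC(OCc3ccccc3)C2 | intermediate
3 | hept-1-yne | CCCCCC#C | starting material
4 | lithium hept-1-ynide (formed in the flask, not isolated) | [Li+].[C-]#CCCCCC | intermediate
5 | 3-(benzyloxy)-1-(oct-2-yn-1-yl)cyclobutan-1-ol (cis/trans mixture) | CCCCCC#CCC1(O)CC(OCc2ccccc2)C1 | intermediate
6 | [3-(benzyloxy)-1-(oct-2-yn-1-yl)cyclobutoxy](tert-butyl)dimethylsilane (cis/trans mixture) | CCCCCC#CCC1(O[Si](C)(C)C(C)(C)C)CC(OCc2ccccc2)C1 | intermediate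
7 | 3-(tert-butyldimethylsilyloxy)-3-(oct-2-yn-1-yl)cyclobutan-1-ol (cis/trans mixture) | CCCCCC#CCC1(O[Si](C)(C)C(C)(C)C)CC(O)C1 | intermediate
8 | 3-(tert-butyldimethylsilyloxy)-3-(oct-2-yn-1-yl)cyclobutan-1-one | CCCCCC#CCC1(O[Si](C)(C)C(C)(C)C)CC(=O)C1 | intermediate
9 | lithium (S)-3-(tert-butyldimethylsilyloxy)-3-(oct-2-yn-1-yl)cyclobut-1-en-1-olate (formed in the flask, not isolated) | CCCCCC#CC[C@@]1(O[Si](C)(C)C(C)(C)C)C=C([O-])C1.[Li+] | intermediate
10 | (S)-3-(tert-butyldimethylsilyloxy)-3-(oct-2-yn-1-yl)-1-(trimethylsilyloxy)cyclobut-1-ene | CCCCCC#CC[C@@]1(O[Si](C)(C)C(C)(C)C)C=C(O[Si](C)(C)C)C1 | intermediate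
11 | sodium trichloroacetate | [Na+].[O-]C(=O)C(Cl)(Cl)Cl | starting material
12 | (3S)-3-(tert-butyldimethylsilyloxy)-5,5-dichloro-3-(oct-2-yn-1-yl)-1-(trimethylsilyloxy)bicyclo[2.1.0]pentane (both ring-fusion faces; formed in the flask, not isolated) | CCCCCC#CC[C@@]1(O[Si](C)(C)C(C)(C)C)C2C(Cl)(Cl)C2(O[Si](C)(C)C)C1 | intermediate
13 | (S)-4-(tert-butyldimethylsilyloxy)-2-chloro-4-(oct-2-yn-1-yl)cyclopent-2-en-1-one | CCCCCC#CC[C@@]1(O[Si](C)(C)C(C)(C)C)C=C(Cl)C(=O)C1 | intermediate
14 | (S)-4-(tert-butyldimethylsilyloxy)-2-chloro-4-[(Z)-oct-2-en-1-yl]cyclopent-2-en-1-one | CCCCC/C=C\C[C@@]1(O[Si](C)(C)C(C)(C)C)C=C(Cl)C(=O)C1 | intermediate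
15 | methyl hex-5-ynoate | C#CCCCC(=O)OC | starting material
16 | methyl 6-lithiohex-5-ynoate, the lithium acetylide of 15 (formed in the flask, not isolated) | [Li+].[C-]#CCCCC(=O)OC | intermediate
17 | methyl 7-hydroxyhept-5-ynoate | OCC#CCCCC(=O)OC | intermediate
18 | methyl (Z)-7-hydroxyhept-5-enoate | OC/C=C\CCCC(=O)OC | intermediate
19 | methyl (Z)-7-oxohept-5-enoate | O=C/C=C\CCCC(=O)OC | intermediate
20 | lithium (S)-3-(tert-butyldimethylsilyloxy)-5-chloro-3-[(Z)-oct-2-en-1-yl]cyclopenta-1,4-dien-1-olate (formed in the flask, not isolated) | CCCCC/C=C\C[C@@]1(O[Si](C)(C)C(C)(C)C)C=C(Cl)C([O-])=C1.[Li+] | intermediate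
21 | methyl (5Z,12S,14Z)-12-(tert-butyldimethylsilyloxy)-10-chloro-7-hydroxy-9-oxoprosta-5,10,14-trienoate (mixture at C7 and C8) | CCCCC/C=C\C[C@@]1(O[Si](C)(C)C(C)(C)C)C=C(Cl)C(=O)C1C(O)/C=C\CCCC(=O)OC | intermediate
22 | methyl (5Z,12S,14Z)-12-(tert-butyldimethylsilyloxy)-10-chloro-7-(methanesulfonyloxy)-9-oxoprosta-5,10,14-trienoate (formed in the flask, not isolated) | CCCCC/C=C\C[C@@]1(O[Si](C)(C)C(C)(C)C)C=C(Cl)C(=O)C1C(OS(C)(=O)=O)/C=C\CCCC(=O)OC | intermediate
23 | methyl (5Z,7E,12R,14Z)-12-(tert-butyldimethylsilyloxy)-10-chloro-9-oxoprosta-5,7,10,14-tetraenoate | CCCCC/C=C\C[C@@]1(O[Si](C)(C)C(C)(C)C)C=C(Cl)C(=O)/C1=C/C=C\CCCC(=O)OC | intermediate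
24 | methyl (5Z,7E,12R,14Z)-10-chloro-12-hydroxy-9-oxoprosta-5,7,10,14-tetraenoate | CCCCC/C=C\C[C@@]1(O)C=C(Cl)C(=O)/C1=C/C=C\CCCC(=O)OC | intermediate
25 | methyl (5Z,7E,12R,14Z)-12-acetoxy-10-chloro-9-oxoprosta-5,7,10,14-tetraenoate | CCCCC/C=C\C[C@@]1(OC(C)=O)C=C(Cl)C(=O)/C1=C/C=C\CCCC(=O)OC | target

**Step count**

Total steps: 15. Longest linear sequence: 12 steps (steps 1–8 and 12–15, from 1); the side chain (steps 9–11, from 15) joins at step 12.

**Steps most likely to fail**

Step 6. The chiral amide may discriminate poorly between the C8 and C11 methylenes, because the silyloxy and propargyl groups at C3 bias the ring only weakly, and the enolate may lose silyloxide before it is trapped. Either would leave 10, and hence 13, in low enantiomeric purity. The fallback sets out from 13 of insufficient enantiomeric purity and returns to the route at 13. Corey–Bakshi–Shibata reduction of the C9 ketone with (S)-1-methyl-3,3-diphenyltetrahydro-1H,3H-pyrrolo[1,2-c][1,3,2]oxazaborole and catecholborane (toluene, −78 °C; catecholborane spares the alkyne) is catalyst-controlled and turns the two enantiomers into diastereomers. (S)-13 should give (1R,4S)-4-(tert-butyldimethylsilyloxy)-2-chloro-4-(oct-2-yn-1-yl)cyclopent-2-en-1-ol F1, and its antipode the (1R,4R)-diastereomeric alcohol F2. These are separated on silica, and F1 alone is reoxidised with Dess–Martin periodinane to 13.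

Step 7. Conrotatory opening of the donor-substituted cyclobutene to a silyloxydiene, hydrolytic loss of the enol ether, or consumption of the carbene elsewhere may outrun cyclopropanation. The fallback sets out from 10 and returns at 13, and it separates the carbon insertion from the chlorination. Furukawa cyclopropanation (Et2Zn, CH2I2, 0 °C) gives (3S)-3-(tert-butyldimethylsilyloxy)-3-(oct-2-yn-1-yl)-1-(trimethylsilyloxy)bicyclo[2.1.0]pentane F3. Oxidative opening of its ring-fusion bond with FeCl3 in DMF (Ito–Saegusa ring enlargement) gives the 3-chlorocyclopentanone F4, which is not isolated but dehydrochlorinated with NaOAc in MeOH to (S)-4-(tert-butyldimethylsilyloxy)-4-(oct-2-yn-1-yl)cyclopent-2-en-1-one F5. Nucleophilic epoxidation (H2O2, NaOH, MeOH, 0 °C) gives the 2,3-epoxy ketone F6. HCl in ether opens it at C10 to the chlorohydrin F7, which loses water to give 13.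

Step 13. The elimination may show poor geometric control at C7=C8, and the allylic mesylate may ionise and scramble the 5Z alkene. The fallback sets out from 14 and 17 and returns at 23, carrying C5–C6 as an alkyne through the condensation. Oxidation of 17 (PhI(OAc)2, TEMPO) gives methyl 7-oxohept-5-ynoate F8. Its aldol addition to dienolate 20 (made from 14 as in step 12) gives the propargylic aldol F9. Mesylation and elimination by way of the propargylic mesylate F10 give the 7E enynone F11; the slim alkynyl group is expected to favour that geometry, and no Z alkene at C5 is exposed to the elimination. Semihydrogenation of the conjugated alkyne over Pd/CaCO3/Pb(OAc)2 with quinoline then sets 5Z last and gives 23.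

**Further compounds**

F1 | step 6 | (1R,4S)-4-(tert-butyldimethylsilyloxy)-2-chloro-4-(oct-2-yn-1-yl)cyclopent-2-en-1-ol | CCCCCC#CC[C@@]1(O[Si](C)(C)C(C)(C)C)C=C(Cl)[C@H](O)C1
F2 | step 6 | (1R,4R)-4-(tert-butyldimethylsilyloxy)-2-chloro-4-(oct-2-yn-1-yl)cyclopent-2-en-1-ol | CCCCCC#CC[C@]1(O[Si](C)(C)C(C)(C)C)C=C(Cl)[C@H](O)C1
F3 | step 7 | (3S)-3-(tert-butyldimethylsilyloxy)-3-(oct-2-yn-1-yl)-1-(trimethylsilyloxy)bicyclo[2.1.0]pentane (both ring-fusion faces) | CCCCCC#CC[C@@]1(O[Si](C)(C)C(C)(C)C)C2CC2(O[Si](C)(C)C)C1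
F4 | step 7 | (4S)-4-(tert-butyldimethylsilyloxy)-3-chloro-4-(oct-2-yn-1-yl)cyclopentan-1-one (C3 epimers, not isolated) | CCCCCC#CC[C@@]1(O[Si](C)(C)C(C)(C)C)C(Cl)CC(=O)C1
F5 | step 7 | (S)-4-(tert-butyldimethylsilyloxy)-4-(oct-2-yn-1-yl)cyclopent-2-en-1-one | CCCCCC#CC[C@@]1(O[Si](C)(C)C(C)(C)C)C=CC(=O)C1
F6 | step 7 | (4S)-4-(tert-butyldimethylsilyloxy)-4-(oct-2-yn-1-yl)-6-oxabicyclo[3.1.0]hexan-2-one (epoxide face mixture) | CCCCCC#CC[C@@]1(O[Si](C)(C)C(C)(C)C)C2OC2C(=O)C1
F7 | step 7 | (4S)-4-(tert-butyldimethylsilyloxy)-2-chloro-3-hydroxy-4-(oct-2-yn-1-yl)cyclopentan-1-one (not isolated) | CCCCCC#CC[C@@]1(O[Si](C)(C)C(C)(C)C)C(O)C(Cl)C(=O)C1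
F8 | step 13 | methyl 7-oxohept-5-ynoate | O=CC#CCCCC(=O)OC
F9 | step 13 | methyl (12S,14Z)-12-(tert-butyldimethylsilyloxy)-10-chloro-7-hydroxy-9-oxoprosta-10,14-dien-5-ynoate (mixture at C7 and C8) | CCCCC/C=C\C[C@@]1(O[Si](C)(C)C(C)(C)C)C=C(Cl)C(=O)C1C(O)C#CCCCC(=O)OC
F10 | step 13 | methyl (12S,14Z)-12-(tert-butyldimethylsilyloxy)-10-chloro-7-(methanesulfonyloxy)-9-oxoprosta-10,14-dien-5-ynoate (not isolated) | CCCCC/C=C\C[C@@]1(O[Si](C)(C)C(C)(C)C)C=C(Cl)C(=O)C1C(OS(C)(=O)=O)C#CCCCC(=O)OC
F11 | step 13 | methyl (7E,12R,14Z)-12-(tert-butyldimethylsilyloxy)-10-chloro-9-oxoprosta-7,10,14-trien-5-ynoate | CCCCC/C=C\C[C@@]1(O[Si](C)(C)C(C)(C)C)C=C(Cl)C(=O)/C1=C/C#CCCCC(=O)OC
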